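(The readings are calculated on assumed constants; the scatter is artificial.)

The pitfall with a straight rise is to read a time constant from it; oak and alder climb straight and then stop, which looks less like a decay than like a feed that ends.

| setting | oak | alder | flask |
|---|---|---|---|
| Q | 0.50 M | 0.50 M | 0.50 M |
| X | 0.40 M | 0.90 M | 0.600 M |
| D | 0.050 M | 0.050 M | 0.0500 M |
| remark | run made earlier | run made earlier |  |
| time |  |  | 10 d |

| run | time / d | Z / % | E / % |
|---|---|---|---|
| oak | 0.500 | 13.2 | 0.8 |
| oak | 0.833 | 23.6 | 0 |
| oak | 1.67 | 50.5 | 1.7 |
| oak | 3.00 | 80.4 | 17.6 |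
| oak | 6.00 | 81.6 | 17.4 |
| alder | 0.500 | 15.4 | 0 |
| alder | 1.67 | 50.7 | 0.6 |
| alder | 3.00 | 86.8 | 23.4 |
| alder | 4.00 | 93.0 | 28.4 |
| alder | 6.00 | 91.4 | 30.1 |

(scatter of a reading: 1 percentage point)

- Z is meant together with its E
- solid, in amounts per volume of the solution: Q, X, E
- at the start none of Q is in solution
- at the start none of X is in solution
- J means what is dissolved; the solid is not counted in it
- J is what Q becomes in solution

1. Z and E together at 10 d, in percent of the Q charged
2. concentration of J in solution at 10 d, in percent of saturation

I call the steady making of Z, read from alder between 0.500 d and 1.67 d, the feed 0.151 M/d. My first guess is that the feed follows the charge of X. But oak, over the same span, reads 0.159 M/d, about the same, although alder holds 2.25 times its X. So over this span the rate does not follow the charge of X: it is zero order in that charge.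

Oak ends at 0.408 M of Z against 0.40 M of X, its limiting reagent. The flask has X to spare, so I take alder's plateau, 92.2%, which needs a finish time of 3.06 d, a third of the 10 d asked.

The objection is that the missing 0.0390 M of Q might stand as J. But alder's Z does not rise from 4.00 d to 6.00 d beside 0.439 M of spare X, and that shortfall is less than the 0.050 M of D. So I expect that Q to be taken by D, and J near zero.

The forecast differs on J: it gives 91.5% and 75% of saturation, reading alder's shortfall as “an equilibrium or a small loss”.

The flask gives 91.2% and J at 0% of saturation.

    Q ⇌ J, rate k1*(cs1 - [J]) while solid is left; crystals form when [J] > cs1 (solubility = 0.280 M, k = 1.40 × 10⁻⁴ /s)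
    E ⇌ Z, rate k2*(cs2 - [Z]) while solid is left; crystals form when [Z] > cs2 (solubility = 0.310 M, k = 9.60 × 10⁻⁴ /s)
    X ⇌ L, rate k3*(cs3 - [L]) while solid is left; crystals form when [L] > cs3 (solubility = 0.210 M, k = 8.90 × 10⁻⁶ /s)
    J + L → Z (k = 0.00100 /M/s)
    Q + D → G (k = 1.60 × 10⁻⁴ /M/s)

Q stands at 0% in the flask, and G holds 8.80%. The feed serves again on a neighbour flask, charged with 2.0 M of Q: at the feed, its 0.600 M of X lasts 3.97 d, and at 10 d it shows Z 30.0% of its Q, or 0.600 M, with X 0%, L 0 M and Q 53.5%. In the flask itself the finish time of 3.06 d falls before 5.00 d, where Z and E already stand at 91.2%. Ten times the time changes nothing: at 100 d, L is 0.144 M and Z with E is 91.2%.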